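**Plan**

1. Retrosynthesis: the aryl–vinyl bond of the styryl arm is cut first (Negishi coupling of an alkenylmetal, made from a terminal alkyne, with 6-bromo-7-methoxycoumarin). The quaternary methyl is then returned to a formyl group, and the two ring bonds CH2–CH2 and C(aryl-bearing)–C(quaternary) are cut together in a Diels–Alder reaction.
2. Enabling feature: in the cyclohexene ring the C(CH3)=CH double bond lies between the aryl-bearing CH and a CH2–CH2–C(quaternary) unit. This is the retron of a [4+2] addition of the 6-(3-methylbuta-1,3-dienyl)coumarin (the C15 unit of which the target is the formal dimer) to a 1,1-disubstituted ethene.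
3. Forward: coumarin ring by Wittig/lactonisation, then Heck reaction and dehydration to the diene; Sonogashira coupling and oxidation to a 2-alkynylacrolein; the Diels–Alder reaction closes the carbocycle; CHO is reduced to CH3 and the alkyne is turned into the second (E)-coumarinylethenyl arm with the same bromide.
4. Helpers: the formyl group (activation, handle for the chiral Lewis acid, endo director; later the quaternary methyl) and the silylalkyne (latent (E)-ethenyl arm, chosen because an alkyne, unlike a styryl group, should not trap the transient neopentyl radical of the deoxygenation).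
5. Stereochemistry: both stereocentres arise in the Diels–Alder step, the relative configuration from the endo mode and the absolute one from the chiral oxazaborolidinium catalyst. The alkene geometries come from the Heck reaction and from syn-hydrozirconation.

Key step: step 6

Assumption: the sense of induction in step 6 is assigned from the formyl C–H···O pre-transition-state model for 2-substituted acroleins and is not certain; should the adduct prove to be the mirror image, the catalyst made from the (S)-oxazaborolidine is used instead, with no other change.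

**Route**

Step 1
Reactants: 1 5-bromo-2-hydroxy-4-methoxybenzaldehyde; 2 ethyl 2-(triphenyl-λ5-phosphanylidene)acetate
Product: 4 6-bromo-7-methoxy-2H-chromen-2-one, via cinnamate ester 3 (not isolated)
Conditions: N,N-diethylaniline, reflux (about 210 °C)
Reagents that add atoms: none
Why: Wittig olefination of the salicylaldehyde with the stabilised ylide, followed at this temperature by E/Z equilibration and lactonisation of the (Z)-cinnamate onto the free phenol, is the standard one-pot coumarin synthesis and leaves the aryl bromide untouched.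

Step 2
Reactants: 4 6-bromo-7-methoxy-2H-chromen-2-one; 5 2-methylbut-3-en-2-ol
Product: 6 6-[(E)-3-hydroxy-3-methylbut-1-en-1-yl]-7-methoxy-2H-chromen-2-one
Conditions: Pd(OAc)2 (cat.), P(o-tol)3, Et3N, DMF, 100 °C
Reagents that add atoms: none
Why: Mizoroki–Heck reaction of the aryl bromide with the monosubstituted alkene, in which syn-β-hydride elimination can only occur toward the benzylic hydrogen because the carbinol carbon carries none, should give the (E)-styrenyl tertiary alcohol.

Step 3
Reactants: 6 6-[(E)-3-hydroxy-3-methylbut-1-en-1-yl]-7-methoxy-2H-chromen-2-one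
Product: 8 7-methoxy-6-[(E)-3-methylbuta-1,3-dien-1-yl]-2H-chromen-2-one, via sulfamate ester 7 (not isolated)
Conditions: methyl N-(triethylammoniosulfonyl)carbamate, THF, rt to 50 °C; product kept cold and dilute and used at once
Reagents that add atoms: none
Why: Burgess-type dehydration of the tertiary alcohol through its sulfamate ester by intramolecular syn-elimination can only take a methyl hydrogen and should give the 2-substituted 1,3-diene under neutral conditions that spare this acid- and heat-sensitive diene.

Step 4
Reactants: 9 2-bromoprop-2-en-1-ol; 10 ethynyltrimethylsilane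
Product: 11 2-methylidene-4-(trimethylsilyl)but-3-yn-1-ol
Conditions: PdCl2(PPh3)2 (cat.), CuI (cat.), i-Pr2NH, THF, rt
Reagents that add atoms: none
Why: Sonogashira coupling of the vinyl bromide with the terminal alkyne should proceed at room temperature in the presence of the free allylic alcohol and give the cross-conjugated enynol.

Step 5
Reactants: 11 2-methylidene-4-(trimethylsilyl)but-3-yn-1-ol
Product: 12 2-methylidene-4-(trimethylsilyl)but-3-ynal
Conditions: activated MnO2 (excess), CH2Cl2, 0 °C to rt; filtered and used at once as a cold solution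
Reagents that add atoms: none
Why: MnO2 oxidises the allylic, enyne-conjugated primary alcohol selectively to the 2-substituted acrolein under neutral heterogeneous conditions, so the polymerisation-prone enynal need not be stored or purified.

Step 6
Reactants: 8 7-methoxy-6-[(E)-3-methylbuta-1,3-dien-1-yl]-2H-chromen-2-one; 12 2-methylidene-4-(trimethylsilyl)but-3-ynal
Product: 13 (1R,2R)-2-(7-methoxy-2-oxo-2H-chromen-6-yl)-4-methyl-1-[(trimethylsilyl)ethynyl]cyclohex-3-ene-1-carbaldehyde (formyl cis to the aryl group)
Conditions: (R)-3,3-diphenyl-1-(2-methylphenyl)tetrahydro-1H,3H-pyrrolo[1,2-c][1,3,2]oxazaborole (0.2 equiv) protonated with HN(SO2CF3)2 (0.17 equiv), CH2Cl2, −78 to −40 °C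
Reagents that add atoms: none
Why: Concerted, asynchronous, normal-electron-demand [4+2] cycloaddition of diene 8 (HOMO raised by the 3-methyl and 1-aryl groups) to the boron-bound, LUMO-lowered 2-alkynylacrolein 12; the closest known reaction type is the oxazaborolidinium-catalysed enantioselective Diels–Alder reaction of 2-substituted acroleins with acyclic dienes. The cyclohexene ring is closed in an intermolecular [4πs+2πs] mode by two σ-bonds, the more advanced CH2–CH2 bond between the diene terminus C4 and the methylidene carbon of 12 and the bond between the aryl-bearing C1 and the new quaternary carbon, while the ring C=C appears between C2 and C3 of the diene. The regiochemistry ("ortho" to aryl, "para" to methyl) follows from matching the largest HOMO coefficient at the diene CH2 terminus with the largest LUMO coefficient at the enal β-carbon. The relative configuration (formyl cis to aryl) needs the endo orientation of the catalyst-bound formyl group toward the (E)-diene with the slim alkynyl arm exo, a mode that here, unlike with cyclopentadiene, no bridging CH2 disfavours. The absolute configuration of both centres is set by the catalyst: the formyl C–H···O contact with the ring oxygen should hold the s-trans enal over one C-phenyl group so that the diene reaches only the open C2-Re face of 12 (CHO > alkynyl > CH2). Chemoselectivity for the enal C=C over the silylalkyne and over self-dimerisation of 8 rests on the exclusive activation of the carbonyl-conjugated C=C at −78 °C.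

Step 7
Reactants: 13 (1R,2R)-2-(7-methoxy-2-oxo-2H-chromen-6-yl)-4-methyl-1-[(trimethylsilyl)ethynyl]cyclohex-3-ene-1-carbaldehyde; 14 4-methylbenzenesulfonohydrazide
Product: 15 N'-[(E)-{(1R,2S)-2-(7-methoxy-2-oxo-2H-chromen-6-yl)-4-methyl-1-[(trimethylsilyl)ethynyl]cyclohex-3-en-1-yl}methylidene]-4-methylbenzenesulfonohydrazide
Conditions: THF/EtOH, AcOH (cat.), rt to 40 °C
Reagents that add atoms: none
Why: Condensation of the aldehyde, the only carbonyl group reactive toward the weakly nucleophilic sulfonyl hydrazide, should give the (E)-tosylhydrazone, and the quaternary α-carbon rules out epimerisation.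

Step 8
Reactants: 15 N'-[(E)-{(1R,2S)-2-(7-methoxy-2-oxo-2H-chromen-6-yl)-4-methyl-1-[(trimethylsilyl)ethynyl]cyclohex-3-en-1-yl}methylidene]-4-methylbenzenesulfonohydrazide
Product: 18 7-methoxy-6-{(1S,6S)-3,6-dimethyl-6-[(trimethylsilyl)ethynyl]cyclohex-2-en-1-yl}-2H-chromen-2-one, via N-boryl hydrazide 16 (not isolated), via alkyldiazene 17 (not isolated)
Conditions: catecholborane, CHCl3, 0 °C; then NaOAc·3H2O, reflux
Reagents that add atoms: none
Why: Caglioti-type reduction, in which hydride transfer from catecholborane to C=N gives the N-boryl hydrazide, acetate-induced loss of sulfinate gives the alkyldiazene and this expels N2 to leave the methyl group, should spare lactone, alkenes and silylalkyne.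

Step 9
Reactants: 18 7-methoxy-6-{(1S,6S)-3,6-dimethyl-6-[(trimethylsilyl)ethynyl]cyclohex-2-en-1-yl}-2H-chromen-2-one
Product: 19 6-[(1S,6S)-6-ethynyl-3,6-dimethylcyclohex-2-en-1-yl]-7-methoxy-2H-chromen-2-one
Conditions: K2CO3 (cat.), MeOH/CH2Cl2, 0 °C to rt, short reaction time
Reagents that add atoms: none
Why: Base-catalysed methanolysis of the C(sp)–Si bond (protodesilylation) should unmask the terminal alkyne under conditions mild and brief enough for the coumarin lactone.

Step 10
Reactants: 19 6-[(1S,6S)-6-ethynyl-3,6-dimethylcyclohex-2-en-1-yl]-7-methoxy-2H-chromen-2-one; 4 6-bromo-7-methoxy-2H-chromen-2-one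
Product: 22 7-methoxy-6-[(E)-2-[(1R,2S)-2-(7-methoxy-2-oxo-2H-chromen-6-yl)-1,4-dimethylcyclohex-3-en-1-yl]ethenyl]-2H-chromen-2-one, via alkenylzirconocene chloride 20 (not isolated), via alkenylzinc chloride 21 (not isolated)
Conditions: Cp2Zr(H)Cl, THF, 0 °C to rt; then ZnCl2, 4, Pd(PPh3)4 (cat.), THF, 45 °C
Reagents that add atoms: none
Why: Syn-hydrozirconation of the terminal alkyne places zirconium on the terminal carbon and fixes the (E)-geometry, and transmetalation to zinc followed by Pd-catalysed Negishi coupling with bromide 4 proceeds with retention to give the (E)-styryl arm without touching the two stereocentres.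

**Compound list**

1 | 5-bromo-2-hydroxy-4-methoxybenzaldehyde | O=Cc1cc(Br)c(OC)cc1O | starting material
2 | ethyl 2-(triphenyl-λ5-phosphanylidene)acetate | CCOC(=O)C=P(c1ccccc1)(c1ccccc1)c1ccccc1 | starting material
3 | ethyl (Z)-3-(5-bromo-2-hydroxy-4-methoxyphenyl)prop-2-enoate | CCOC(=O)/C=C\c1cc(Br)c(OC)cc1O | intermediate
4 | 6-bromo-7-methoxy-2H-chromen-2-one | COc1cc2oc(=O)ccc2cc1Br | intermediate
5 | 2-methylbut-3-en-2-ol | CC(C)(O)C=C | starting material
6 | 6-[(E)-3-hydroxy-3-methylbut-1-en-1-yl]-7-methoxy-2H-chromen-2-one | COc1cc2oc(=O)ccc2cc1/C=C/C(C)(C)O | intermediate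
7 | triethylammonium salt of the N-(methoxycarbonyl)sulfamate ester of alcohol 6 | COc1cc2oc(=O)ccc2cc1/C=C/C(C)(C)OS(=O)(=O)[N-]C(=O)OC.CC[NH+](CC)CC | intermediate
8 | 7-methoxy-6-[(E)-3-methylbuta-1,3-dien-1-yl]-2H-chromen-2-one | COc1cc2oc(=O)ccc2cc1/C=C/C(C)=C | intermediate
9 | 2-bromoprop-2-en-1-ol | OCC(Br)=C | starting material
10 | ethynyltrimethylsilane | C#C[Si](C)(C)C | starting material
11 | 2-methylidene-4-(trimethylsilyl)but-3-yn-1-ol | C=C(CO)C#C[Si](C)(C)C | intermediate
12 | 2-methylidene-4-(trimethylsilyl)but-3-ynal | C=C(C=O)C#C[Si](C)(C)C | intermediate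
13 | (1R,2R)-2-(7-methoxy-2-oxo-2H-chromen-6-yl)-4-methyl-1-[(trimethylsilyl)ethynyl]cyclohex-3-ene-1-carbaldehyde, formyl cis to aryl | C[Si](C)(C)C#C[C@@]1(C=O)CCC(C)=C[C@@H]1c1cc2ccc(=O)oc2cc1OC | intermediate
14 | 4-methylbenzenesulfonohydrazide | Cc1ccc(cc1)S(=O)(=O)NN | starting material
15 | N'-[(E)-{(1R,2S)-2-(7-methoxy-2-oxo-2H-chromen-6-yl)-4-methyl-1-[(trimethylsilyl)ethynyl]cyclohex-3-en-1-yl}methylidene]-4-methylbenzenesulfonohydrazide | C[Si](C)(C)C#C[C@@]1(/C=N/NS(=O)(=O)c2ccc(C)cc2)CCC(C)=C[C@@H]1c1cc2ccc(=O)oc2cc1OC | intermediate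
16 | N'-(1,3,2-benzodioxaborol-2-yl)-N'-{[(1R,2S)-2-(7-methoxy-2-oxo-2H-chromen-6-yl)-4-methyl-1-[(trimethylsilyl)ethynyl]cyclohex-3-en-1-yl]methyl}-4-methylbenzenesulfonohydrazide | C[Si](C)(C)C#C[C@@]1(CN(B2Oc3ccccc3O2)NS(=O)(=O)c2ccc(C)cc2)CCC(C)=C[C@@H]1c1cc2ccc(=O)oc2cc1OC | intermediate
17 | {[(1R,2S)-2-(7-methoxy-2-oxo-2H-chromen-6-yl)-4-methyl-1-[(trimethylsilyl)ethynyl]cyclohex-3-en-1-yl]methyl}diazene | C[Si](C)(C)C#C[C@@]1(CN=N)CCC(C)=C[C@@H]1c1cc2ccc(=O)oc2cc1OC | intermediate
18 | 7-methoxy-6-{(1S,6S)-3,6-dimethyl-6-[(trimethylsilyl)ethynyl]cyclohex-2-en-1-yl}-2H-chromen-2-one, methyl cis to aryl | C[Si](C)(C)C#C[C@@]1(C)CCC(C)=C[C@@H]1c1cc2ccc(=O)oc2cc1OC | intermediate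
19 | 6-[(1S,6S)-6-ethynyl-3,6-dimethylcyclohex-2-en-1-yl]-7-methoxy-2H-chromen-2-one | C#C[C@@]1(C)CCC(C)=C[C@@H]1c1cc2ccc(=O)oc2cc1OC | intermediate
20 | (E)-alkenylzirconocene chloride from 19, Cp2Zr(Cl) on the terminal vinyl carbon, both stereocentres as in 19 | Cl[Zr](C1C=CC=C1)(C1C=CC=C1)/C=C/[C@@]1(C)CCC(C)=C[C@@H]1c1cc2ccc(=O)oc2cc1OC | intermediate
21 | (E)-alkenylzinc chloride from 20, both stereocentres as in 19 | Cl[Zn]/C=C/[C@@]1(C)CCC(C)=C[C@@H]1c1cc2ccc(=O)oc2cc1OC | intermediate
22 | 7-methoxy-6-[(E)-2-[(1R,2S)-2-(7-methoxy-2-oxo-2H-chromen-6-yl)-1,4-dimethylcyclohex-3-en-1-yl]ethenyl]-2H-chromen-2-one | COc1cc2oc(=O)ccc2cc1/C=C/[C@@]1(C)CCC(C)=C[C@@H]1c1cc2ccc(=O)oc2cc1OC | target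

**Step count and risks**

Total step count: 10. Longest linear sequence: 8 steps (steps 1, 2, 3, 6, 7, 8, 9, 10).

Steps most likely to fail:

Step 6. The cycloaddition may proceed with insufficient endo preference (the endo/exo outcome for this diene class under Lewis acid catalysis is not secure) or with the wrong facial sense. The catalyst may also be sequestered by the Lewis-basic lactone carbonyl, or the diene may oligomerise under the strong Lewis acid. Fallback: diene 8 is heated alone in toluene at about 110 °C. Its uncatalysed [4+2] cyclodimerisation (the dienyl group of one molecule as diene, the terminal C=C of a second as dienophile, the larger styryl group exo) should give the racemic dimer without helper groups, that is 22 together with its enantiomer 7-methoxy-6-[(E)-2-[(1S,2R)-2-(7-methoxy-2-oxo-2H-chromen-6-yl)-1,4-dimethylcyclohex-3-en-1-yl]ethenyl]-2H-chromen-2-one F1. Preparative HPLC on an amylose tris(3,5-dimethylphenylcarbamate) phase separates the two, and the route is rejoined at 22.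

Step 8. Hydride transfer to the hindered hydrazone next to the quaternary carbon may be slow, and material may be lost through side reactions of the alkyldiazene. Fallback: aldehyde 13 is reduced with NaBH4/CeCl3·7H2O in MeOH at −40 °C, which should touch only the formyl group, to the primary alcohol 6-{(1S,6R)-6-(hydroxymethyl)-3-methyl-6-[(trimethylsilyl)ethynyl]cyclohex-2-en-1-yl}-7-methoxy-2H-chromen-2-one F2. Treatment with 1,1'-thiocarbonyldiimidazole and DMAP in CH2Cl2 gives O-{[(1R,2S)-2-(7-methoxy-2-oxo-2H-chromen-6-yl)-4-methyl-1-[(trimethylsilyl)ethynyl]cyclohex-3-en-1-yl]methyl} 1H-imidazole-1-carbothioate F3. Bu3SnH and AIBN in toluene at 110 °C (Barton–McCombie deoxygenation) then cleave the C–O bond, and the route is rejoined at 18.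

Step 10. Cp2Zr(H)Cl may reduce the lactone carbonyls in competition with the alkyne, or the coupling at the ortho-methoxy aryl bromide may be sluggish with erosion of the alkene geometry. Fallback: alkyne 19 is semihydrogenated with H2 over Pd/CaCO3 poisoned with Pb(OAc)2 and quinoline to 6-[(1S,6R)-6-ethenyl-3,6-dimethylcyclohex-2-en-1-yl]-7-methoxy-2H-chromen-2-one F4. A Mizoroki–Heck reaction of F4 with bromide 4 (Pd(OAc)2, P(o-tol)3, Et3N, DMF, 100 °C), in which β-hydride elimination is possible only toward the benzylic hydrogen, should give the (E)-alkene, and the route is rejoined at 22.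

Further compounds
F1 | step 6 | 7-methoxy-6-[(E)-2-[(1S,2R)-2-(7-methoxy-2-oxo-2H-chromen-6-yl)-1,4-dimethylcyclohex-3-en-1-yl]ethenyl]-2H-chromen-2-one | COc1cc2oc(=O)ccc2cc1/C=C/[C@]1(C)CCC(C)=C[C@H]1c1cc2ccc(=O)oc2cc1OC
F2 | step 8 | 6-{(1S,6R)-6-(hydroxymethyl)-3-methyl-6-[(trimethylsilyl)ethynyl]cyclohex-2-en-1-yl}-7-methoxy-2H-chromen-2-one | C[Si](C)(C)C#C[C@@]1(CO)CCC(C)=C[C@@H]1c1cc2ccc(=O)oc2cc1OC
F3 | step 8 | O-{[(1R,2S)-2-(7-methoxy-2-oxo-2H-chromen-6-yl)-4-methyl-1-[(trimethylsilyl)ethynyl]cyclohex-3-en-1-yl]methyl} 1H-imidazole-1-carbothioate | C[Si](C)(C)C#C[C@@]1(COC(=S)n2ccnc2)CCC(C)=C[C@@H]1c1cc2ccc(=O)oc2cc1OC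
F4 | step 10 | 6-[(1S,6R)-6-ethenyl-3,6-dimethylcyclohex-2-en-1-yl]-7-methoxy-2H-chromen-2-one | C=C[C@@]1(C)CCC(C)=C[C@@H]1c1cc2ccc(=O)oc2cc1OC
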